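Count the product in per cent of the starting material charged, not in molar. In that unit a flask shows what it does with its charge, and the alder run can be read from its neighbours.

| setting | oak | larch | maple | alder |
|---|---|---|---|---|
| starting material | 0.0800 M | 0.0320 M | 0.0800 M | 0.0400 M |
| free catalyst | 0.00640 M | 0.00640 M | 0.00320 M | 0.00320 M |
| time |  |  |  | 12 min |

| oak run: time / min | oak run: [product] / M | larch run: time / min | larch run: [product] / M | maple run: time / min | maple run: [product] / M |
|---|---|---|---|---|---|
| 0.43 | 0.0015 | 0.43 | 2 × 10⁻⁴ | 0.43 | 0.0012 |
| 1.3 | 0.0041 | 1.3 | 0.0014 | 1.3 | 0.0025 |
| 2.5 | 0.0098 | 2.5 | 0.0024 | 2.5 | 0.0047 |
| 4.0 | 0.0124 | 4.0 | 0.0027 | 4.0 | 0.0072 |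
| 5.7 | 0.0149 | 5.7 | 0.0033 | 5.7 | 0.0084 |
| 7.6 | 0.0170 | 7.6 | 0.0036 | 7.6 | 0.0100 |
| 9.7 | 0.0170 | 9.7 | 0.0041 | 9.7 | 0.0106 |
| 12 | 0.0178 | 12 | 0.0035 | 12 | 0.0107 |

(each reading ± 4 × 10⁻⁴ M)

* the power of [starting material] that the first rate follows, about the charge of the oak run; measure it at two percent of starting material made into product (one fixed amount of product, the same in the runs compared)
* the power of [free catalyst] that the first rate follows, about the charge of the oak run; measure it at two percent of starting material made into product
* product in the alder run at 12 min, as a share of the starting material charged

- Overall: starting material -> product, with free catalyst as catalyst.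
- Constant volume, constant temperature.
- What is held in complexes is read along with the free species.
- An order is taken over about fifteen percent of the charge, up and down.

Write the balance of the catalyst first, bound forms counted. The oak run made 2.78 product per catalyst charged, so the catalyst is not used up one for one.

Now build your reckoning up. Take the main step at the first power of starting material, which is pseudo-first-order. The share reached at a given time then depends on the catalyst and not on the charge. The alder run has the catalyst of the maple run, so on this first picture it takes the maple share, read from the last 2 readings:

maple share = 13.3 %

Next add the stop, since the oak, larch and maple curves flatten far short of their charges. The maple readings at 4.0 min and 12 min give a time constant of 3.58 min. At 12 min, on that time constant, 3.50 % of the rise remains, so this addition leaves the number nearly where it was, and you may treat the maple share as a plateau.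

Then add the charge. The oak share is 21.7 % and the larch share is 11.9 %, at the same catalyst, so the first picture does not hold: the share is larger in the oak run. Call the power with which the plateau share grows with the charge the share power:

share power = ln(oak share / larch share) / ln(oak charge / larch charge) = 0.660

Taking that power, read at the higher catalyst, over to the lower one, you find that halving the charge from the maple run to the alder run lowers the number:

alder share = maple share × (alder charge / maple charge)^(share power) = 8.42 %

One more than the share power, 1.66, is then the power with which the plateau amount of product, in molar, grows with the charge from the larch run to the oak run.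

The forecast gave 1.6 for the order in starting material, 0.9 for the order in free catalyst and, by “scaling the plateau from maple and larch”, 8.8 % for the alder run, a little above your 8.42 %.

The simulation gives 1.2 for the order in starting material, 0.87 for the order in free catalyst and 8.30 % for the alder run.

    free catalyst + starting material ⇌ catalyst-substrate complex, settled at all times (73.50 M⁻¹)
    catalyst-substrate complex + starting material ⇌ doubly bound catalyst, settled at all times (4.420 M⁻¹)
    doubly bound catalyst → product + catalyst-substrate complex (2.682 min⁻¹)
    starting material + product → 2 product (5.754 M⁻¹ min⁻¹)
    starting material → decomposed substrate (0.3012 min⁻¹)

The alder run stays low mainly because starting material turns into decomposed substrate: with that loss taken away, the alder run reaches 58.9 % at 12 min, not 8.30 %. Your share power carries the larch rate of 8.2 × 10⁻⁴ M min⁻¹, taken where two percent of the oak charge has turned, up to 0.00374 M min⁻¹ for the oak run, which stands at 0.0038 M min⁻¹ at that same amount. Around the oak charge the order is 1.2, and the same loss lifts it there, from 1.0 in the oak run without it.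

All runs are calculated for an exercise, noise included.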